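**Strategy.** The route rests on cutting the C3–C4 bond of the butyrolactone (O1, C2=O, C3, C4, C5). The key step exploits the fact that C4, the ring carbon carrying the ring B benzyl group, is in the open chain merely the central CH2 of a 3-arylpropyl ester, in a 1,5-relationship to the carbon that becomes C3. A chiral divalent rhodium carboxamidate turns the achiral diazoacetate into a carbene that inserts into one enantiotopic C–H bond, closing the lactone and setting C4 in one operation. C3 is then set by trans-selective enolate benzylation, and the threo arylglycerol ether is grown on the ring B phenol by an Evans syn-aldol reaction.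

Key step: step 4

Assumption: ring A is the aryl of the C3 benzyl group, ring B the aryl of the C4 benzyl group, ring C the aryl of the glycerol unit (C7 benzylic, C8 ether-bearing, C9 primary); Rh2(4R-MPPIM)4, the tetrakis[methyl (4R)-2-oxo-1-(3-phenylpropanoyl)imidazolidine-4-carboxylate] complex of divalent dirhodium, is taken as the catalyst enantiomer that delivers the (R)-lactone, its antipode being used if the sense proves opposite.

Step 1
Reactants: 1 3-(4-hydroxy-3-methoxyphenyl)propan-1-ol (dihydroconiferyl alcohol)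
Product: 3 3-[3-methoxy-4-(triisopropylsilyloxy)phenyl]propan-1-ol, via sodium phenoxide 2 (not isolated)
Conditions: NaH (1.0 equiv), THF, 0 °C; then TIPSCl, 0 °C to rt
Reagents that add atoms: triisopropylsilyl chloride, CC(C)[Si](Cl)(C(C)C)C(C)C
Why: One equivalent of base should deprotonate only the far more acidic phenol, and the phenoxide is silylated by the hindered chlorosilane while the neutral primary alcohol stays free (chemoselective silyl ether formation).

Step 2
Reactants: 3 3-[3-methoxy-4-(triisopropylsilyloxy)phenyl]propan-1-ol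
Product: 4 3-[3-methoxy-4-(triisopropylsilyloxy)phenyl]propyl bromoacetate
Conditions: BrCH2COBr, NaHCO3, MeCN, 0 °C
Reagents that add atoms: bromoacetyl bromide, O=C(Br)CBr
Why: Acylation of the primary alcohol by the acyl bromide (esterification) should be fast at 0 °C, and the aryl silyl ether tolerates the weak base.

Step 3
Reactants: 4 3-[3-methoxy-4-(triisopropylsilyloxy)phenyl]propyl bromoacetate
Product: 7 3-[3-methoxy-4-(triisopropylsilyloxy)phenyl]propyl diazoacetate, via alkylated ditosylhydrazide 5 (not isolated), via glyoxylate tosylhydrazone 6 (not isolated)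
Conditions: TsNHNHTs, DBU, THF, 0 °C
Reagents that add atoms: N,N'-ditosylhydrazine, Cc1ccc(cc1)S(=O)(=O)NNS(=O)(=O)c1ccc(C)cc1
Why: SN2 alkylation of the ditosylhydrazide anion by the bromoacetate followed by two base-induced sulfinate eliminations (the second of the Bamford–Stevens type) should give the diazoacetate under conditions that leave ester and silyl ether untouched.

Step 4
Reactants: 7 3-[3-methoxy-4-(triisopropylsilyloxy)phenyl]propyl diazoacetate
Product: 8 (R)-4-[3-methoxy-4-(triisopropylsilyloxy)benzyl]dihydrofuran-2(3H)-one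
Conditions: Rh2(4R-MPPIM)4 (1 mol %), CH2Cl2, reflux, slow addition of 7
Reagents that add atoms: none
Why: The rhodium carboxamidate should decompose 7 with loss of N2 to an electrophilic rhodium carbene, which inserts in a concerted, asynchronous three-centre transition state into one C–H bond of the central methylene of the arylpropyl chain and so creates the C3–C4 bond of the lactone. The closest known reaction type is the intramolecular C–H insertion of alkyl diazoacetates to γ-butyrolactones catalysed by chiral divalent rhodium carboxamidates, applied here to a silyl-protected guaiacylpropyl ester. The five-membered ring closes by 1,5-insertion (carbene carbon to the carbon β to the ester oxygen), the geometrically favoured mode for diazoacetates. The single new stereocentre, C4, is set by the catalyst alone: the chiral imidazolidinone carboxamidate ligands distinguish the two enantiotopic hydrogens of the prochiral CH2, and the ligand enantiomer is chosen for the (R)-lactone. The step needs regioselectivity for this methylene over the benzylic CH2 (six-membered lactone) and the O–CH2 (four-membered lactone), and chemoselectivity over carbene dimerisation and addition to the electron-rich arene; the weakly electrophilic carboxamidate-bound carbene, the preference for five-membered closure and slow addition of 7 should secure it. Because the diazoacetate carries no α-substituent, no 1,2-hydride shift can compete, and C3 is left as a CH2 for the later alkylation.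

Step 5
Reactants: 9 4-benzyloxy-3-methoxybenzyl alcohol
Product: 10 4-benzyloxy-3-methoxybenzyl bromide
Conditions: PBr3, Et2O, 0 °C
Reagents that add atoms: phosphorus tribromide, BrP(Br)Br
Why: Bromination of the activated benzylic alcohol through its phosphite ester should be fast and leaves the aryl benzyl ether intact; the bromide is used freshly.

Step 6
Reactants: 8 (R)-4-[3-methoxy-4-(triisopropylsilyloxy)benzyl]dihydrofuran-2(3H)-one; 10 4-benzyloxy-3-methoxybenzyl bromide
Product: 12 (3R,4R)-3-(4-benzyloxy-3-methoxybenzyl)-4-[3-methoxy-4-(triisopropylsilyloxy)benzyl]dihydrofuran-2(3H)-one, via lithium enolate 11 (not isolated)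
Conditions: LiN(SiMe3)2, THF, −78 °C; then 10, DMPU, −78 to −40 °C
Reagents that add atoms: none
Why: In this lactone enolate alkylation the benzylic bromide should approach the planar enolate on the face opposite the C4 benzyl group, so that C3 is set trans to C4 (3R) under substrate control, trans being also the thermodynamically preferred arrangement.

Step 7
Reactants: 12 (3R,4R)-3-(4-benzyloxy-3-methoxybenzyl)-4-[3-methoxy-4-(triisopropylsilyloxy)benzyl]dihydrofuran-2(3H)-one
Product: 13 (3R,4R)-3-(4-benzyloxy-3-methoxybenzyl)-4-(4-hydroxy-3-methoxybenzyl)dihydrofuran-2(3H)-one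
Conditions: TBAF, AcOH, THF, 0 °C
Reagents that add atoms: none
Why: Fluoride-mediated desilylation should free only the ring B phenol, the acetic acid buffer protecting the lactone and its trans C3 centre from base.

Step 8
Reactants: 13 (3R,4R)-3-(4-benzyloxy-3-methoxybenzyl)-4-(4-hydroxy-3-methoxybenzyl)dihydrofuran-2(3H)-one; 14 (S)-4-benzyl-3-(chloroacetyl)oxazolidin-2-one
Product: 15 (S)-4-benzyl-3-(2-{4-[((3R,4R)-4-(4-benzyloxy-3-methoxybenzyl)-5-oxotetrahydrofuran-3-yl)methyl]-2-methoxyphenoxy}acetyl)oxazolidin-2-one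
Conditions: K2CO3, KI (cat.), MeCN, 40 °C
Reagents that add atoms: none
Why: Williamson etherification of the phenoxide at the strongly activated α-halo carbonyl carbon (iodide-assisted SN2) should outrun acyl transfer and leaves the lactone stereocentres untouched.

Step 9
Reactants: 15 the aryloxyacetyl imide of step 8; 16 4-benzyloxy-3-methoxybenzaldehyde (O-benzylvanillin)
Product: 19 (S)-4-benzyl-3-[(2S,3R)-3-(4-benzyloxy-3-methoxyphenyl)-3-hydroxy-2-{4-[((3R,4R)-4-(4-benzyloxy-3-methoxybenzyl)-5-oxotetrahydrofuran-3-yl)methyl]-2-methoxyphenoxy}propanoyl]oxazolidin-2-one, via boron enolate 17 (not isolated), via boron aldolate 18 (not isolated)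
Conditions: Bu2BOTf, iPr2NEt, CH2Cl2, −78 to 0 °C; then 16, −78 to 0 °C; then pH 7 phosphate buffer, MeOH, H2O2, 0 °C
Reagents that add atoms: none
Why: In this Evans syn-aldol reaction the much more acidic imide is enolised selectively to the Z boron enolate, which adds through a closed chair transition state on the face away from the benzyl group of the (S)-auxiliary, so that C8 and C7 are set together, syn (threo), with the configurations of the target.

Step 10
Reactants: 19 the syn-aldol adduct of step 9
Product: 20 (3R,4R)-3-(4-benzyloxy-3-methoxybenzyl)-4-{4-[(1R,2R)-1-(4-benzyloxy-3-methoxyphenyl)-1,3-dihydroxypropan-2-yloxy]-3-methoxybenzyl}dihydrofuran-2(3H)-one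
Conditions: NaBH4, THF/H2O, 0 °C
Reagents that add atoms: none
Why: Borohydride reductive cleavage of the N-acyloxazolidinone should take the activated exocyclic imide carbonyl to the primary alcohol faster than the γ-lactone reacts, without touching C7 or C8.

Step 11
Reactants: 20 the dibenzyl-protected diol of step 10
Product: 21 (3R,4R)-3-(4-hydroxy-3-methoxybenzyl)-4-{4-[(1R,2R)-1,3-dihydroxy-1-(4-hydroxy-3-methoxyphenyl)propan-2-yloxy]-3-methoxybenzyl}dihydrofuran-2(3H)-one (the target)
Conditions: H2 (1 atm), 10% Pd/C, EtOAc/MeOH, rt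
Reagents that add atoms: none
Why: Hydrogenolysis of the two aryl benzyl ethers under neutral conditions should be faster than cleavage of the benzylic C7–OH or of the alkyl aryl ether, and no stereocentre is affected.

**Compound list**

1 | 3-(4-hydroxy-3-methoxyphenyl)propan-1-ol | COc1cc(CCCO)ccc1O | starting material
2 | sodium phenoxide of 1 (not isolated) | COc1cc(CCCO)ccc1[O-].[Na+] | intermediate
3 | 3-[3-methoxy-4-(triisopropylsilyloxy)phenyl]propan-1-ol | COc1cc(CCCO)ccc1O[Si](C(C)C)(C(C)C)C(C)C | intermediate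
4 | 3-[3-methoxy-4-(triisopropylsilyloxy)phenyl]propyl bromoacetate | COc1cc(CCCOC(=O)CBr)ccc1O[Si](C(C)C)(C(C)C)C(C)C | intermediate
5 | N-alkylated N,N'-ditosylhydrazide of 4 (not isolated) | COc1cc(CCCOC(=O)CN(NS(=O)(=O)c2ccc(C)cc2)S(=O)(=O)c2ccc(C)cc2)ccc1O[Si](C(C)C)(C(C)C)C(C)C | intermediate
6 | glyoxylate ester tosylhydrazone (not isolated) | COc1cc(CCCOC(=O)C=NNS(=O)(=O)c2ccc(C)cc2)ccc1O[Si](C(C)C)(C(C)C)C(C)C | intermediate
7 | 3-[3-methoxy-4-(triisopropylsilyloxy)phenyl]propyl diazoacetate | COc1cc(CCCOC(=O)C=[N+]=[N-])ccc1O[Si](C(C)C)(C(C)C)C(C)C | intermediate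
8 | (R)-4-[3-methoxy-4-(triisopropylsilyloxy)benzyl]dihydrofuran-2(3H)-one | O=C1OC[C@H](Cc2ccc(O[Si](C(C)C)(C(C)C)C(C)C)c(OC)c2)C1 | intermediate
9 | 4-benzyloxy-3-methoxybenzyl alcohol | COc1cc(CO)ccc1OCc1ccccc1 | starting material
10 | 4-benzyloxy-3-methoxybenzyl bromide | COc1cc(CBr)ccc1OCc1ccccc1 | intermediate
11 | lithium enolate of 8 (not isolated) | [Li+].[O-]C1=C[C@@H](Cc2ccc(O[Si](C(C)C)(C(C)C)C(C)C)c(OC)c2)CO1 | intermediate
12 | (3R,4R)-3-(4-benzyloxy-3-methoxybenzyl)-4-[3-methoxy-4-(triisopropylsilyloxy)benzyl]dihydrofuran-2(3H)-one | COc1cc(C[C@H]2C(=O)OC[C@@H]2Cc2ccc(O[Si](C(C)C)(C(C)C)C(C)C)c(OC)c2)ccc1OCc1ccccc1 | intermediate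
13 | (3R,4R)-3-(4-benzyloxy-3-methoxybenzyl)-4-(4-hydroxy-3-methoxybenzyl)dihydrofuran-2(3H)-one | COc1cc(C[C@H]2C(=O)OC[C@@H]2Cc2ccc(O)c(OC)c2)ccc1OCc1ccccc1 | intermediate
14 | (S)-4-benzyl-3-(chloroacetyl)oxazolidin-2-one | O=C(CCl)N1[C@@H](Cc2ccccc2)COC1=O | starting material
15 | (S)-4-benzyl-3-(2-{4-[((3R,4R)-4-(4-benzyloxy-3-methoxybenzyl)-5-oxotetrahydrofuran-3-yl)methyl]-2-methoxyphenoxy}acetyl)oxazolidin-2-one | COc1cc(C[C@H]2C(=O)OC[C@@H]2Cc2ccc(OCC(=O)N3[C@@H](Cc4ccccc4)COC3=O)c(OC)c2)ccc1OCc1ccccc1 | intermediate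
16 | 4-benzyloxy-3-methoxybenzaldehyde | COc1cc(C=O)ccc1OCc1ccccc1 | starting material
17 | Z dibutylboron enolate of 15 (not isolated) | COc1cc(C[C@H]2C(=O)OC[C@@H]2Cc2ccc(O/C=C(\OB(CCCC)CCCC)N3[C@@H](Cc4ccccc4)COC3=O)c(OC)c2)ccc1OCc1ccccc1 | intermediate
18 | dibutylboron aldolate (not isolated) | COc1cc(C[C@H]2C(=O)OC[C@@H]2Cc2ccc(O[C@H](C(=O)N3[C@@H](Cc4ccccc4)COC3=O)[C@H](OB(CCCC)CCCC)c3ccc(OCc4ccccc4)c(OC)c3)c(OC)c2)ccc1OCc1ccccc1 | intermediate
19 | (2S,3R) syn-aldol adduct on the (S)-auxiliary | COc1cc(C[C@H]2C(=O)OC[C@@H]2Cc2ccc(O[C@H](C(=O)N3[C@@H](Cc4ccccc4)COC3=O)[C@H](O)c3ccc(OCc4ccccc4)c(OC)c3)c(OC)c2)ccc1OCc1ccccc1 | intermediate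
20 | (3R,4R)-3-(4-benzyloxy-3-methoxybenzyl)-4-{4-[(1R,2R)-1-(4-benzyloxy-3-methoxyphenyl)-1,3-dihydroxypropan-2-yloxy]-3-methoxybenzyl}dihydrofuran-2(3H)-one | COc1cc(C[C@H]2C(=O)OC[C@@H]2Cc2ccc(O[C@H](CO)[C@H](O)c3ccc(OCc4ccccc4)c(OC)c3)c(OC)c2)ccc1OCc1ccccc1 | intermediate
21 | (3R,4R)-3-(4-hydroxy-3-methoxybenzyl)-4-{4-[(1R,2R)-1,3-dihydroxy-1-(4-hydroxy-3-methoxyphenyl)propan-2-yloxy]-3-methoxybenzyl}dihydrofuran-2(3H)-one | COc1cc(C[C@H]2C(=O)OC[C@@H]2Cc2ccc(O[C@H](CO)[C@H](O)c3ccc(O)c(OC)c3)c(OC)c2)ccc1O | target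

**Step count.** Total: 11 steps. Longest linear sequence: 10 steps (steps 1, 2, 3, 4, 6, 7, 8, 9, 10, 11); step 5 is a one-step side branch.

**Steps most likely to fail**

Step 4. The carbene may be diverted into benzylic insertion, dimerisation or arene addition, or the catalyst may give insufficient enantiocontrol at C4. The fallback makes the same C3–C4 bond by auxiliary-controlled alkylation instead of by insertion, setting out from alcohol 3. Oxidation (TEMPO cat., PhI(OAc)2, MeCN/H2O) should give 3-[3-methoxy-4-(triisopropylsilyloxy)phenyl]propanoic acid F1. Acylation of (S)-4-benzyloxazolidin-2-one through the pivaloyl mixed anhydride (PivCl, Et3N, LiCl, THF) should give (S)-4-benzyl-3-{3-[3-methoxy-4-(triisopropylsilyloxy)phenyl]propanoyl}oxazolidin-2-one F2. Its sodium enolate (NaN(SiMe3)2, THF, −78 °C) should be alkylated by tert-butyl bromoacetate on the face away from the auxiliary benzyl group to give tert-butyl (R)-3-[(S)-4-benzyl-2-oxooxazolidine-3-carbonyl]-4-[3-methoxy-4-(triisopropylsilyloxy)phenyl]butanoate F3. LiBH4 (THF, MeOH, 0 °C) should cleave the auxiliary to tert-butyl (R)-3-(hydroxymethyl)-4-[3-methoxy-4-(triisopropylsilyloxy)phenyl]butanoate F4, and TFA in CH2Cl2 should cleave the tert-butyl ester and close the ring to lactone 8, where the route continues with step 6.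

Step 10. Hydride may attack the lactone as well as the imide, or the basic medium may trigger retro-aldol cleavage or epimerisation at C8. The fallback separates auxiliary removal from reduction, setting out from aldol adduct 19. LiOH/H2O2 (THF/H2O, 0 °C) with acidic work-up, which recloses any opened lactone, should give (2S,3R)-3-(4-benzyloxy-3-methoxyphenyl)-3-hydroxy-2-{4-[((3R,4R)-4-(4-benzyloxy-3-methoxybenzyl)-5-oxotetrahydrofuran-3-yl)methyl]-2-methoxyphenoxy}propanoic acid F5. BH3·SMe2 (THF, 0 °C) should then reduce the carboxylic acid in preference to the lactone and give diol 20, where the route continues with step 11.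

Step 8. The phenoxide may attack the imide carbonyl (acyl transfer with loss of the auxiliary) in competition with SN2 etherification. The fallback builds the imide by N-acylation instead, setting out from phenol 13. Alkylation with tert-butyl bromoacetate (K2CO3, acetone) should give tert-butyl 2-{4-[((3R,4R)-4-(4-benzyloxy-3-methoxybenzyl)-5-oxotetrahydrofuran-3-yl)methyl]-2-methoxyphenoxy}acetate F6. TFA in CH2Cl2 should give 2-{4-[((3R,4R)-4-(4-benzyloxy-3-methoxybenzyl)-5-oxotetrahydrofuran-3-yl)methyl]-2-methoxyphenoxy}acetic acid F7. Coupling with (S)-4-benzyloxazolidin-2-one through the pivaloyl mixed anhydride (PivCl, Et3N, LiCl, THF) should give imide 15, where the route continues with step 9.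

**Further compounds**

F1 | step 4 | 3-[3-methoxy-4-(triisopropylsilyloxy)phenyl]propanoic acid | COc1cc(CCC(=O)O)ccc1O[Si](C(C)C)(C(C)C)C(C)C
F2 | step 4 | (S)-4-benzyl-3-{3-[3-methoxy-4-(triisopropylsilyloxy)phenyl]propanoyl}oxazolidin-2-one | COc1cc(CCC(=O)N2[C@@H](Cc3ccccc3)COC2=O)ccc1O[Si](C(C)C)(C(C)C)C(C)C
F3 | step 4 | tert-butyl (R)-3-[(S)-4-benzyl-2-oxooxazolidine-3-carbonyl]-4-[3-methoxy-4-(triisopropylsilyloxy)phenyl]butanoate | COc1cc(C[C@H](CC(=O)OC(C)(C)C)C(=O)N2[C@@H](Cc3ccccc3)COC2=O)ccc1O[Si](C(C)C)(C(C)C)C(C)C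
F4 | step 4 | tert-butyl (R)-3-(hydroxymethyl)-4-[3-methoxy-4-(triisopropylsilyloxy)phenyl]butanoate | COc1cc(C[C@H](CC(=O)OC(C)(C)C)CO)ccc1O[Si](C(C)C)(C(C)C)C(C)C
F5 | step 10 | (2S,3R)-3-(4-benzyloxy-3-methoxyphenyl)-3-hydroxy-2-{4-[((3R,4R)-4-(4-benzyloxy-3-methoxybenzyl)-5-oxotetrahydrofuran-3-yl)methyl]-2-methoxyphenoxy}propanoic acid | COc1cc(C[C@H]2C(=O)OC[C@@H]2Cc2ccc(O[C@H](C(=O)O)[C@H](O)c3ccc(OCc4ccccc4)c(OC)c3)c(OC)c2)ccc1OCc1ccccc1
F6 | step 8 | tert-butyl 2-{4-[((3R,4R)-4-(4-benzyloxy-3-methoxybenzyl)-5-oxotetrahydrofuran-3-yl)methyl]-2-methoxyphenoxy}acetate | COc1cc(C[C@H]2C(=O)OC[C@@H]2Cc2ccc(OCC(=O)OC(C)(C)C)c(OC)c2)ccc1OCc1ccccc1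
F7 | step 8 | 2-{4-[((3R,4R)-4-(4-benzyloxy-3-methoxybenzyl)-5-oxotetrahydrofuran-3-yl)methyl]-2-methoxyphenoxy}acetic acid | COc1cc(C[C@H]2C(=O)OC[C@@H]2Cc2ccc(OCC(=O)O)c(OC)c2)ccc1OCc1ccccc1
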